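Cuts (guaiane numbering): the C8 and C11 ester C–O bonds go first. The enone is then traced to a guaia-3,5-diene, whose C3=C4 and C5=C6 bonds are cut together. The open chain is cut at C7–C8 (allylboration), C1–C2 (imide alkylation) and C5≡C4/C4–C15 (alkyne homologation, methylation).
Enabling feature: C5 is the sp2 atom shared by five-membered ring A and seven-membered ring B, flanked by methyl-bearing C4 in ring A and by C6 in ring B. C15–C4≡C5 can therefore be a propynyl group on C1 that takes a carbene from C6 and passes it on to C3.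
Forward: the chain C5–C1–C10–C9–C8 comes from methyl hydrogen (R)-3-methylglutarate, C2–C3 from prenyl bromide, and C6–C7–C11 from 2-methylbut-3-yn-2-ol. In one flask ring B closes first (C5=C6) and ring A second (C3=C4). Hydroboration, oxidation and an alkene shift then give the enone, and the two acylations finish the route.
Stereochemistry: C10 is bought, C1 comes from an Evans alkylation, and C7/C8 come from an E-allylboronate (anti) under chiral phosphoric acid control. The cascade creates no stereocentre, and the enone is made under conditions that leave C1 alone.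
Design point: the ring A alkene is capped as a prenyl group so that ruthenium can load only on the C6 vinyl group. A carbene on C3 would sit two atoms from the alkyne and could reach it only by a cyclobutene-forming exo closure or an uncommon endo closure.

Key step: step 13

Remark: guaiane numbering is used for every intermediate. The target is read as (1R,7S,8R,10S), with H-1, the C10 methyl, the C8 oxygen and C11 all on the same face of ring B.

Step 1
Reactants: 1 methyl hydrogen (R)-3-methylglutarate; 2 (4R)-4-benzyl-1,3-oxazolidin-2-one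
Product: 4 methyl (3R)-5-[(4R)-4-benzyl-2-oxo-1,3-oxazolidin-3-yl]-3-methyl-5-oxopentanoate, via mixed pivalic anhydride 3 (not isolated)
Conditions: t-BuCOCl, Et3N, THF, −20 °C; then LiCl, 2, −20 °C to rt
Reagents that add atoms: none
Why: Mixed-anhydride N-acylation of an Evans oxazolidinone activates only the free acid arm of 1, so the methyl ester arm stays differentiated and C10 is untouched.

Step 2
Reactants: 4 imide; 5 prenyl bromide (1-bromo-3-methylbut-2-ene)
Product: 7 methyl (3S,4R)-4-{[(4R)-4-benzyl-2-oxo-1,3-oxazolidin-3-yl]carbonyl}-3,7-dimethyloct-6-enoate, via sodium Z-enolate 6 (not isolated)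
Conditions: NaN(SiMe3)2, THF, −78 °C; then 5, −78 to −40 °C
Reagents that add atoms: none
Why: In this Evans asymmetric alkylation the imide, more acidic than the ester, gives the chelated Z-enolate 6, whose face on the side of the benzyl group is blocked, so the reactive allylic bromide enters from the opposite face and sets C1 as R.

Step 3
Reactants: 7 alkylated imide
Product: 8 methyl (3S,4R)-4-[(ethylsulfanyl)carbonyl]-3,7-dimethyloct-6-enoate
Conditions: EtSH, n-BuLi, THF, 0 °C
Reagents that add atoms: ethanethiol, CCS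
Why: In this thiolate cleavage of the imide (transthioesterification) the soft, weakly basic lithium thiolate attacks the exocyclic carbonyl even next to a branched carbon, leaves the methyl ester and C1 alone and returns the auxiliary.

Step 4
Reactants: 8 thioester
Product: 9 methyl (3S,4R)-4-formyl-3,7-dimethyloct-6-enoate
Conditions: Et3SiH, Pd/C (5 mol %), acetone, rt
Reagents that add atoms: none
Why: The Fukuyama reduction turns only the thioester into the aldehyde under neutral conditions, so the methyl ester, the trisubstituted alkene and the α-stereocentre C1 should survive, and no hydroxy ester that could lactonise is ever formed.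

Step 5
Reactants: 9 aldehyde ester
Product: 10 methyl (3S,4R)-4-ethynyl-3,7-dimethyloct-6-enoate
Conditions: dimethyl (1-diazo-2-oxopropyl)phosphonate, K2CO3, MeOH, 0 °C to rt
Reagents that add atoms: dimethyl (1-diazo-2-oxopropyl)phosphonate (Ohira–Bestmann reagent), COP(=O)(OC)C(=[N+]=[N-])C(C)=O
Why: The Seyferth–Gilbert homologation in its Ohira–Bestmann form converts the aldehyde through an alkylidene carbene and a 1,2-hydrogen shift into the terminal alkyne (C4 added) with a base mild enough to keep C1, and methanol cannot scramble a methyl ester.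

Step 6
Reactants: 10 alkynyl ester
Product: 11 (3S,4R)-4-ethynyl-3,7-dimethyloct-6-enal
Conditions: i-Bu2AlH (1.1 equiv), CH2Cl2, −78 °C; aq potassium sodium tartrate
Reagents that add atoms: none
Why: Partial ester reduction with i-Bu2AlH at −78 °C stops at the aldehyde oxidation level, and neither the terminal alkyne nor the prenyl group is hydroaluminated at this temperature.

Step 7
Reactants: 12 2-methylbut-3-yn-2-ol
Product: 13 triethyl[(2-methylbut-3-yn-2-yl)oxy]silane
Conditions: Et3SiCl, imidazole, 4-(dimethylamino)pyridine (5 mol %), DMF, rt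
Reagents that add atoms: chlorotriethylsilane, CC[Si](Cl)(CC)CC
Why: This routine silylation masks the tertiary hydroxyl during the boron chemistry with a poor leaving group that disfavours 1,4-elimination of the later allylboronate and that comes off together with the C8 ether in step 16.

Step 8
Reactants: 13 silyl ether
Product: 14 (E)-4,4,5,5-tetramethyl-2-{3-methyl-3-[(triethylsilyl)oxy]but-1-en-1-yl}-1,3,2-dioxaborolane
Conditions: pinacolborane, Cp2Zr(H)Cl (10 mol %), Et3N (10 mol %), neat, 60 °C
Reagents that add atoms: pinacolborane, [H]B1OC(C)(C)C(C)(C)O1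
Why: Zirconocene-hydride-catalysed hydroboration of a terminal alkyne is a syn addition that places boron on the unhindered terminal carbon, so only the E-alkenylboronate should form.

Step 9
Reactants: 14 alkenylboronate
Product: 16 (E)-4,4,5,5-tetramethyl-2-{4-methyl-4-[(triethylsilyl)oxy]pent-2-en-1-yl}-1,3,2-dioxaborolane, via chloromethyl boronate complex 15 (not isolated)
Conditions: BrCH2Cl, n-BuLi, THF, −78 °C to rt
Reagents that add atoms: bromochloromethane, ClCBr
Why: In the Matteson homologation chloromethyllithium made in situ adds to boron, and 1,2-migration of the alkenyl group with loss of chloride inserts the CH2 group with retention of the E geometry.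

Step 10
Reactants: 11 aldehyde; 16 E-allylboronate
Product: 18 (3S,4R,6S,7R)-7-ethynyl-6,10-dimethyl-3-{2-[(triethylsilyl)oxy]propan-2-yl}undeca-1,9-dien-4-ol, via pinacol borate ester 17 (not isolated)
Conditions: (S)-3,3'-bis(2,4,6-triisopropylphenyl)-1,1'-binaphthyl-2,2'-diyl hydrogen phosphate [(S)-TRIP, 10 mol %], 4 Å molecular sieves, toluene, −30 to 0 °C; aq NaHCO3
Reagents that add atoms: none
Why: The chiral-phosphoric-acid-catalysed allylboration runs through a closed chair transition state in which the E geometry of 16 becomes the anti C7/C8 relationship, while the (S)-acid, hydrogen-bonded to the pseudoaxial boronate oxygen and the formyl hydrogen, should direct C7 onto the Si face of 11 and so set 8R and 7S.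

Step 11
Reactants: 18 homoallylic alcohol
Product: 19 (3S,4R,6S,7R)-7-ethynyl-6,10-dimethyl-4-[(triethylsilyl)oxy]-3-{2-[(triethylsilyl)oxy]propan-2-yl}undeca-1,9-diene
Conditions: Et3SiOTf, 2,6-lutidine, CH2Cl2, −78 to 0 °C
Reagents that add atoms: triethylsilyl trifluoromethanesulfonate, CC[Si](CC)(CC)OS(=O)(=O)C(F)(F)F
Why: Silyl triflate silylation is the standard answer to a hindered secondary alcohol, and a second triethylsilyl group allows one global deprotection because C8 and C11 are told apart later by their intrinsic reactivity.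

Step 12
Reactants: 19 terminal alkyne
Product: 21 (3S,4R,6S,7R)-6,10-dimethyl-7-(prop-1-yn-1-yl)-4-[(triethylsilyl)oxy]-3-{2-[(triethylsilyl)oxy]propan-2-yl}undeca-1,9-diene, via lithium acetylide 20 (not isolated)
Conditions: n-BuLi, THF, −78 °C; then MeI, −78 °C to rt
Reagents that add atoms: iodomethane, CI
Why: Deprotonation of the terminal alkyne and SN2 methylation of the acetylide install C15, and the step is placed here because no ester or free hydroxyl is left to compete for the base.

Step 13
Reactants: 21 dienyne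
Product: 24 (1R,7S,8R,10S)-8,11-bis(triethylsilyloxy)guaia-3,5-diene, via C6 ruthenium alkylidene 22 (not isolated), via C4 ruthenium vinylcarbene 23 (not isolated)
Conditions: (H2IMes)(PCy3)Cl2Ru=CHPh (second-generation Grubbs catalyst, 10 mol % in two portions), 1,4-benzoquinone (10 mol %), degassed toluene (2 mM), 80 °C, argon sparge
Reagents that add atoms: none
Why: The benzylidene should exchange only with the monosubstituted C6 vinyl group to give 22, whose Ru=C6 unit adds to C5≡C4 with C6 bonding to the nearer carbon C5, and opening of the ruthenacyclobutene gives C5=C6 and the vinylcarbene 23 on C4. Carbene 23 then undergoes ring-closing alkene metathesis with C3=CMe2, forming C3=C4 and releasing Ru=CMe2, which picks up the vinyl group of the next molecule and expels 2-methylpropene. This is the ene–yne–ene (dienyne) ring-closing metathesis cascade known for fused bicyclic 1,3-dienes, hydroazulenes included, in which a more substituted second alkene is the established way to fix the direction of the relay. Ring B closes in the 7-exo-dig enyne mode, so that only C5 of the alkyne enters it, and ring A closes as a five-membered alkene metathesis in which C4 and C5 both become ring atoms. No stereocentre is created, and C1, C7, C8 and C10 are spectators. The step needs loading at C6 and not at C3, which the prenyl cap secures, while high dilution suppresses cross-metathesis and the slow eight-membered C3=C6 closure cannot compete with capture by the alkyne.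

Step 14
Reactants: 24 guaia-3,5-diene
Product: 26 (1R,3S,4S,7S,8R,10S)-8,11-bis(triethylsilyloxy)guai-5-en-3-ol, via C3 trialkylborane 25 (not isolated)
Conditions: 9-BBN (2.5 equiv), THF, rt to 50 °C; then NaOH, H2O2, 0 °C to rt
Reagents that add atoms: hydrogen peroxide, OO
Why: In this Brown hydroboration–oxidation 9-BBN places boron on the less substituted, unhindered C3 of the ring A alkene whereas C6 is shielded by the C7 side chain, and the two stereocentres made by syn addition (drawn for attack on the face of H-1) are erased in step 15.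

Step 15
Reactants: 26 homoallylic alcohol
Product: 28 (1R,7S,8R,10S)-8,11-bis(triethylsilyloxy)guai-4-en-3-one, via guai-5-en-3-one 27 (not isolated)
Conditions: Dess–Martin periodinane, NaHCO3, CH2Cl2, 0 °C to rt; filter, concentrate; then 1,8-diazabicyclo[5.4.0]undec-7-ene (DBU, 0.2 equiv), CH2Cl2, 0 °C to rt
Reagents that add atoms: none
Why: Dess–Martin oxidation gives the β,γ-unsaturated ketone 27, whose doubly activated C4–H is removed by catalytic DBU so that reprotonation of the dienolate at C6 delivers the tetrasubstituted conjugated enone, the thermodynamic sink, under conditions too mild to deprotonate C1–H of the product.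

Step 16
Reactants: 28 bis-silyl enone
Product: 29 (1R,7S,8R,10S)-8,11-dihydroxyguai-4-en-3-one
Conditions: HF·pyridine, pyridine/THF, 0 °C to rt
Reagents that add atoms: none
Why: Fluoride-driven cleavage removes both triethylsilyl ethers in a buffered, weakly acidic medium, which avoids the base that could epimerise C1 and the strong acid that could dehydrate C11.

Step 17
Reactants: 29 diol
Product: 30 (1R,7S,8R,10S)-11-hydroxy-8-propanoyloxyguai-4-en-3-one
Conditions: (EtCO)2O (1.5 equiv), 4-(dimethylamino)pyridine (10 mol %), pyridine, 0 °C to rt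
Reagents that add atoms: propionic anhydride, CCC(=O)OC(=O)CC
Why: The 4-(dimethylamino)pyridine-catalysed (Steglich-type) acylation is selective for the secondary C8 hydroxyl because the tertiary C11 hydroxyl does not react with an anhydride at or below room temperature.

Step 18
Reactants: 30 hydroxy propionate
Product: 31 (1R,7S,8R,10S)-11-acetoxy-8-propanoyloxyguai-4-en-3-one (CNP0288556.1)
Conditions: Ac2O (10 equiv), 4-(dimethylamino)pyridine (1 equiv), Et3N, CH2Cl2, 40 °C
Reagents that add atoms: acetic anhydride, CC(=O)OC(C)=O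
Why: Forcing Steglich acetylation with excess anhydride and a full equivalent of the acyl-transfer catalyst esterifies the remaining tertiary alcohol, and the non-acidic medium avoids ionisation or dehydration at C11.

Compound list
1 | methyl hydrogen (R)-3-methylglutarate | COC(=O)C[C@H](C)CC(=O)O | starting material
2 | (4R)-4-benzyl-1,3-oxazolidin-2-one | O=C1N[C@H](Cc2ccccc2)CO1 | starting material
3 | mixed anhydride of 1 and pivalic acid (C10 unchanged) | COC(=O)C[C@H](C)CC(=O)OC(=O)C(C)(C)C | intermediate
4 | methyl (3R)-5-[(4R)-4-benzyl-2-oxo-1,3-oxazolidin-3-yl]-3-methyl-5-oxopentanoate | COC(=O)C[C@H](C)CC(=O)N1[C@H](Cc2ccccc2)COC1=O | intermediate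
5 | prenyl bromide (1-bromo-3-methylbut-2-ene) | CC(C)=CCBr | starting material
6 | sodium (Z)-enolate of imide 4 | [Na+].COC(=O)C[C@H](C)/C=C(\[O-])N1[C@H](Cc2ccccc2)COC1=O | intermediate
7 | methyl (3S,4R)-4-{[(4R)-4-benzyl-2-oxo-1,3-oxazolidin-3-yl]carbonyl}-3,7-dimethyloct-6-enoate | CC(C)=CC[C@@H](C(=O)N1[C@H](Cc2ccccc2)COC1=O)[C@@H](C)CC(=O)OC | intermediate
8 | methyl (3S,4R)-4-[(ethylsulfanyl)carbonyl]-3,7-dimethyloct-6-enoate | CC(C)=CC[C@@H](C(=O)SCC)[C@@H](C)CC(=O)OC | intermediate
9 | methyl (3S,4R)-4-formyl-3,7-dimethyloct-6-enoate | CC(C)=CC[C@@H](C=O)[C@@H](C)CC(=O)OC | intermediate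
10 | methyl (3S,4R)-4-ethynyl-3,7-dimethyloct-6-enoate | CC(C)=CC[C@@H](C#C)[C@@H](C)CC(=O)OC | intermediate
11 | (3S,4R)-4-ethynyl-3,7-dimethyloct-6-enal | CC(C)=CC[C@@H](C#C)[C@@H](C)CC=O | intermediate
12 | 2-methylbut-3-yn-2-ol | CC(C)(O)C#C | starting material
13 | triethyl[(2-methylbut-3-yn-2-yl)oxy]silane | C#CC(C)(C)O[Si](CC)(CC)CC | intermediate
14 | (E)-4,4,5,5-tetramethyl-2-{3-methyl-3-[(triethylsilyl)oxy]but-1-en-1-yl}-1,3,2-dioxaborolane | CC[Si](CC)(CC)OC(C)(C)/C=C/B1OC(C)(C)C(C)(C)O1 | intermediate
15 | lithium chloromethyl boronate (ate) complex of 14 | [Li+].CC[Si](CC)(CC)OC(C)(C)/C=C/[B-]1(CCl)OC(C)(C)C(C)(C)O1 | intermediate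
16 | (E)-4,4,5,5-tetramethyl-2-{4-methyl-4-[(triethylsilyl)oxy]pent-2-en-1-yl}-1,3,2-dioxaborolane | CC[Si](CC)(CC)OC(C)(C)/C=C/CB1OC(C)(C)C(C)(C)O1 | intermediate
17 | pinacol borate ester of alcohol 18 (boron on the C8 oxygen) | CC(C)=CC[C@@H](C#C)[C@@H](C)C[C@@H](OB1OC(C)(C)C(C)(C)O1)[C@H](C=C)C(C)(C)O[Si](CC)(CC)CC | intermediate
18 | (3S,4R,6S,7R)-7-ethynyl-6,10-dimethyl-3-{2-[(triethylsilyl)oxy]propan-2-yl}undeca-1,9-dien-4-ol | CC(C)=CC[C@@H](C#C)[C@@H](C)C[C@@H](O)[C@H](C=C)C(C)(C)O[Si](CC)(CC)CC | intermediate
19 | (3S,4R,6S,7R)-7-ethynyl-6,10-dimethyl-4-[(triethylsilyl)oxy]-3-{2-[(triethylsilyl)oxy]propan-2-yl}undeca-1,9-diene | CC(C)=CC[C@@H](C#C)[C@@H](C)C[C@@H](O[Si](CC)(CC)CC)[C@H](C=C)C(C)(C)O[Si](CC)(CC)CC | intermediate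
20 | lithium acetylide of 19 | CC(C)=CC[C@@H](C#C[Li])[C@@H](C)C[C@@H](O[Si](CC)(CC)CC)[C@H](C=C)C(C)(C)O[Si](CC)(CC)CC | intermediate
21 | (3S,4R,6S,7R)-6,10-dimethyl-7-(prop-1-yn-1-yl)-4-[(triethylsilyl)oxy]-3-{2-[(triethylsilyl)oxy]propan-2-yl}undeca-1,9-diene (acyclic dienyne; guaiane 1R,7S,8R,10S) | CC(C)=CC[C@@H](C#CC)[C@@H](C)C[C@@H](O[Si](CC)(CC)CC)[C@H](C=C)C(C)(C)O[Si](CC)(CC)CC | intermediate
22 | (H2IMes)Cl2Ru alkylidene on C6 of the open chain | CC(C)=CC[C@@H](C#CC)[C@@H](C)C[C@@H](O[Si](CC)(CC)CC)[C@H](C=[Ru](Cl)(Cl)=C1N(c2c(C)cc(C)cc2C)CCN1c1c(C)cc(C)cc1C)C(C)(C)O[Si](CC)(CC)CC | intermediate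
23 | (H2IMes)Cl2Ru vinylcarbene on C4, ring B closed (C5=C6), prenyl still on C1 | CC(C)=CC[C@H]1C(C(C)=[Ru](Cl)(Cl)=C2N(c3c(C)cc(C)cc3C)CCN2c2c(C)cc(C)cc2C)=C[C@H](C(C)(C)O[Si](CC)(CC)CC)[C@H](O[Si](CC)(CC)CC)C[C@@H]1C | intermediate
24 | (1R,7S,8R,10S)-8,11-bis(triethylsilyloxy)guaia-3,5-diene | CC1=CC[C@H]2C1=C[C@H](C(C)(C)O[Si](CC)(CC)CC)[C@H](O[Si](CC)(CC)CC)C[C@@H]2C | intermediate
25 | B-(guai-5-en-3-yl)-9-borabicyclo[3.3.1]nonane derived from 24 (boron and H-4 on the face of H-1) | C[C@@H]1[C@@H](B3C4CCCC3CCC4)C[C@H]2C1=C[C@H](C(C)(C)O[Si](CC)(CC)CC)[C@H](O[Si](CC)(CC)CC)C[C@@H]2C | intermediate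
26 | (1R,3S,4S,7S,8R,10S)-8,11-bis(triethylsilyloxy)guai-5-en-3-ol | C[C@@H]1[C@@H](O)C[C@H]2C1=C[C@H](C(C)(C)O[Si](CC)(CC)CC)[C@H](O[Si](CC)(CC)CC)C[C@@H]2C | intermediate
27 | (1R,4S,7S,8R,10S)-8,11-bis(triethylsilyloxy)guai-5-en-3-one | C[C@@H]1C(=O)C[C@H]2C1=C[C@H](C(C)(C)O[Si](CC)(CC)CC)[C@H](O[Si](CC)(CC)CC)C[C@@H]2C | intermediate
28 | (1R,7S,8R,10S)-8,11-bis(triethylsilyloxy)guai-4-en-3-one | CC[Si](CC)(CC)O[C@@H]1C[C@H](C)[C@H]2CC(=O)C(C)=C2C[C@@H]1C(C)(C)O[Si](CC)(CC)CC | intermediate
29 | (1R,7S,8R,10S)-8,11-dihydroxyguai-4-en-3-one | O[C@@H]1C[C@H](C)[C@H]2CC(=O)C(C)=C2C[C@@H]1C(C)(C)O | intermediate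
30 | (1R,7S,8R,10S)-11-hydroxy-8-propanoyloxyguai-4-en-3-one | CCC(=O)O[C@@H]1C[C@H](C)[C@H]2CC(=O)C(C)=C2C[C@@H]1C(C)(C)O | intermediate
31 | (1R,7S,8R,10S)-11-acetoxy-8-propanoyloxyguai-4-en-3-one (CNP0288556.1) | CCC(=O)O[C@@H]1C[C@H](C)[C@H]2CC(=O)C(C)=C2C[C@@H]1C(C)(C)OC(C)=O | target

Total step count: 18. Longest linear sequence: 15 (steps 1–6 and 10–18). Steps 7–9 form the three-step side branch to boronate 16.

Steps most likely to fail

Step 13.
- What may go wrong: ruthenium may load only slowly on the congested C6 vinyl group, or the hindered C4 carbene may stall before it reaches the trisubstituted alkene. In either case the catalyst decays and the alkyne is consumed by oligomerisation.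
- Fallback: the two ring closures are uncoupled.
- First closure: setting out from 21, enyne ring-closing metathesis is run under an ethylene atmosphere (1 atm, same catalyst, CH2Cl2, 40 °C). The small methylidene carrier loads more easily at C6, or adds to the alkyne first, which leads to the same product. Ethylene intercepts the C4 carbene, so the monocyclic ring B triene F1 (isopropenyl on C5, prenyl on C1) can be isolated.
- Second closure: ring A is closed in a separate diene ring-closing metathesis between the isopropenyl and prenyl groups with the second-generation Hoveyda–Grubbs catalyst (H2IMes)Cl2Ru(=CH-C6H4-2-O-i-Pr) in toluene at 80–110 °C. This comes back to the route at 24.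

Step 10.
- What may go wrong: the bulky γ-substituent may slow the addition so much that the uncatalysed background reaction erodes the facial selectivity, or the boronate may be lost by protodeboronation or 1,4-elimination.
- Fallback: C7–C8 is made by an auxiliary-controlled aldol reaction, and C11 is built afterwards.
- Aldol: setting out from 11, a boron-mediated Evans syn-aldol with commercial (4S)-4-benzyl-3-[(E)-but-2-enoyl]-1,3-oxazolidin-2-one (n-Bu2BOTf, Et3N, CH2Cl2, −78 to 0 °C, α-attack of the dienolate) should give the α-vinyl syn-aldol imide F2, with 7S and 8R fixed by the auxiliary.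
- Building C11: methanolysis (MeOMgBr, MeOH/CH2Cl2, 0 °C) gives the methyl ester F3. Double methyl addition (MeMgBr, CeCl3, THF, −78 to 0 °C) then gives the C8,C11-diol F4.
- Return: excess Et3SiOTf with 2,6-lutidine silylates both hydroxyls and comes back to the route at 19.

Step 14.
- What may go wrong: the conjugated diene may react sluggishly, or boron may also add at C5=C6, giving regioisomers and double hydroboration.

Further compounds
F1 | step 13 | ring B triene: (1R,7S,8R,10S)-cyclohept-5-ene with isopropenyl on C5, prenyl on C1, methyl on C10, OSiEt3 on C8 and CMe2OSiEt3 on C7 | CC(C)=CC[C@H]1C(C(C)=C)=C[C@H](C(C)(C)O[Si](CC)(CC)CC)[C@H](O[Si](CC)(CC)CC)C[C@@H]1C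
F2 | step 10 | (4S)-4-benzyl-3-[(2S,3R,5S,6R)-2-ethenyl-6-ethynyl-3-hydroxy-5,9-dimethyldec-8-enoyl]-1,3-oxazolidin-2-one | CC(C)=CC[C@@H](C#C)[C@@H](C)C[C@@H](O)[C@H](C=C)C(=O)N1[C@@H](Cc2ccccc2)COC1=O
F3 | step 10 | methyl (2S,3R,5S,6R)-2-ethenyl-6-ethynyl-3-hydroxy-5,9-dimethyldec-8-enoate | CC(C)=CC[C@@H](C#C)[C@@H](C)C[C@@H](O)[C@H](C=C)C(=O)OC
F4 | step 10 | (3S,4R,6S,7R)-7-ethynyl-3-(2-hydroxypropan-2-yl)-6,10-dimethylundeca-1,9-dien-4-ol | CC(C)=CC[C@@H](C#C)[C@@H](C)C[C@@H](O)[C@H](C=C)C(C)(C)O
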